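common to all: solid electrophile 0.97 M
- red: nucleophile 0.84 M; run made earlier
- green: nucleophile 1.4 M; run made earlier
- ash: nucleophile 0.870 M; time 5.0 min
- larch: nucleophile 1.10 M; time 5.0 min
- birch: nucleophile 1.50 M; time 5.0 min

| run | time / min | solid electrophile / % | target / % |
|---|---|---|---|
| red | 0.200 | 94.7 | 0.7 |
| red | 0.667 | 84.4 | 3.0 |
| red | 1.33 | 70.4 | 9.5 |
| red | 2.00 | 57.1 | 15.1 |
| red | 2.50 | 48.0 | 19.3 |
| green | 0.200 | 94.9 | 1.0 |
| green | 0.417 | 89.9 | 2.1 |
| green | 0.667 | 84.0 | 5.4 |
| green | 1.33 | 70.3 | 12.1 |
| green | 2.50 | 46.6 | 28.4 |

(readings scatter by 0.5 percentage points)

- part of the solid electrophile that has reacted (what has only dissolved counts as not reacted) at the end, ash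
- part of the solid electrophile that has reacted (what has only dissolved counts as not reacted) at the end, larch
- part of the solid electrophile that has reacted (what has only dissolved counts as not reacted) at the end, birch
- what raising the concentration of nucleophile from its lowest to its highest value here does to the part of the solid electrophile that has reacted (what has only dissolved counts as not reacted) (changes below 5 percentage points count as none) (it falls / no change / it rises)

- at the start none of the solid electrophile is in solution
- what has only dissolved of solid electrophile counts as not reacted

1. The constants of this flask were not given, so I read one from the runs. At 2.50 min, the share of the charge neither solid nor target was 32.7% in the red run and 25.0% in the green run.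

2. I replaced the rising curve of that share by its mean, taken as half the last value. I took target made per minute as k times that mean times the nucleophile.

3. With nucleophile at its charge, green over red came to 1.15, not one. My objection was that nucleophile falls during a run.

4. How fast it falls was open. One target might cost one nucleophile, or two, if the acid set free takes a second as protonated nucleophile. With two, k was 0.723 /M/min in red and 0.808 /M/min in green, a ratio of 1.12. That shift is about the size of a scatter of 0.5 percentage points on 19.3% of target, so the readings did not tell me the cost. I took two, the dearer case, and the mean 0.766 /M/min.

5. Two per target gives each flask a ceiling, the reach: the nucleophile charge over twice the solid electrophile charge. It is 44.8% for ash, 56.7% for larch and 77.3% for birch.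

6. But a ceiling is no value at 5.0 min. Nucleophile fades pseudo-first-order, so I used the reach times one minus exp(−2 · charge · k · mean share · time). For the mean share over the run I took the share at half time: red's for ash, green's for birch, their mean for larch. That gave 40.9% for ash, 50.0% for larch and 65.2% for birch.

7. The forecast said 47%, 54% and 62%, and it rises, “with nucleophile consumed 1:1”. We differ: its ash stands higher than my reach, and its birch lower than mine.

    nucleophile + acid set free ⇌ protonated nucleophile, settled at all times (K = 564 /M)
    target ⇌ isomer of the product (K = 0.174, k = 0.00497 /s)
    electrophile + nucleophile ⇌ acid set free + target (K = 1.04, k = 0.0136 /M/s)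
    solid electrophile ⇌ electrophile, rate k4*(cs4 - [electrophile]) while solid is left; crystals form when [electrophile] > cs4 (solubility = 0.900 M, k = 0.00458 /s)

Ash gave 40.1%, larch 49.0% and birch 62.6%. Across them it rises, by 23 points. At the end of ash, 11.4% of the charged nucleophile stood free, and protonated nucleophile stood at 0.382 M. Left until 50.0 min, ash gave 45.4%, against its reach of 44.8%. A neighbour of ash with 2.4 M of solid electrophile has a reach of 18.1%, and at 5.00 min it gave 16.2%.

(Readings and results were computed with made-up constants; scatter was added.)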